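**Retrosynthetic overview**
1. Target 20 comes from pentamethoxyflavone 19 by cleavage of the 5-O-methyl ether, and 19 from the 2'-phenol 18 by O-methylation.
2. The strategy rests on ring B: a benzene with oxygen on C2' and C5' (para to each other) and chromone C2 on C1', next to C2'–O. It is cut at C5'–C6', C1'–C2' and C2'–C3' into 2-ethynylchromone 11, the vinyl(methoxy)carbene chromium complex 16 and one of its CO ligands (Dötz benzannulation).
3. Alkyne 11 comes from aldehyde 10 by one-carbon homologation, 10 from alcohol 9, 9 from chromone-2-carboxylate 8, and 8 from acetophenone 5 and diethyl oxalate 6; complex 16 comes from Cr(CO)6 and vinyllithium.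
4. Acetophenone 5 comes from 1,2,3,5-tetramethoxybenzene 2, made from 3,4,5-trimethoxyphenol 1. The phenol is O-methylated before acylation because its direct C-acylation would lead to the 5,6,7- and not the 5,7,8-oxygenation pattern.
5. Ring order: ring A is bought, ring C (pyranone) closes in step 3, ring B is built last in step 8.

Key step: step 8

Remark: the η6-arene chromium complex 17 is not isolated; its SMILES is written as the arene and a Cr(CO)3 fragment joined by a dot.

**Step 1**
Reactants: 1 3,4,5-trimethoxyphenol
Product: 2 1,2,3,5-tetramethoxybenzene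
Conditions: MeI, K2CO3, acetone, reflux
Reagents that add atoms: iodomethane, CI
Why: Williamson O-methylation of the phenoxide (SN2 at MeI) has no competing site and removes the free OH that would otherwise steer the acylation to the wrong ring position.

**Step 2**
Reactants: 2 1,2,3,5-tetramethoxybenzene; 3 acetyl chloride
Product: 5 2-hydroxy-3,4,6-trimethoxyacetophenone, via 2,3,4,6-tetramethoxyacetophenone 4 (not isolated)
Conditions: AcCl, AlCl3 (2.5 equiv), Et2O, 0 °C to reflux; then 1 M HCl
Reagents that add atoms: none
Why: Friedel–Crafts acylation at one of the two equivalent free positions of the electron-rich arene is followed in the same pot by AlCl3 cleavage of the ortho methoxy group squeezed between the acetyl group and the 3-OMe, a selectivity known for such crowded ortho ethers and driven by the six-membered aluminium chelate with the ketone.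

**Step 3**
Reactants: 5 2-hydroxy-3,4,6-trimethoxyacetophenone; 6 diethyl oxalate
Product: 8 ethyl 5,7,8-trimethoxy-4-oxo-4H-chromene-2-carboxylate, via diketo ester 7 (not isolated)
Conditions: NaOEt (4 equiv), EtOH, reflux; then conc. HCl, EtOH, reflux
Reagents that add atoms: none
Why: Crossed Claisen condensation of the methyl ketone enolate with non-enolisable diethyl oxalate, then acid-catalysed attack of the phenol on the 2-keto group with loss of water, is the classical chromone-2-carboxylate synthesis and closes ring C.

**Step 4**
Reactants: 8 ethyl 5,7,8-trimethoxy-4-oxo-4H-chromene-2-carboxylate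
Product: 9 2-(hydroxymethyl)-5,7,8-trimethoxy-4H-chromen-4-one
Conditions: NaBH4 (1 equiv), MeOH, 0 °C
Reagents that add atoms: none
Why: Borohydride reduction of the ester, which is activated by the electron-poor pyranone carbon C2, is known for chromone-2-carboxylates to outrun attack on the vinylogous-ester carbonyl C4 and on C2=C3.

**Step 5**
Reactants: 9 2-(hydroxymethyl)-5,7,8-trimethoxy-4H-chromen-4-one
Product: 10 5,7,8-trimethoxy-4-oxo-4H-chromene-2-carbaldehyde
Conditions: activated MnO2 (10 equiv), CH2Cl2, rt
Reagents that add atoms: none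
Why: The alcohol is allylic to C2=C3, so MnO2 oxidation is selective for it and stops at the aldehyde.

**Step 6**
Reactants: 10 5,7,8-trimethoxy-4-oxo-4H-chromene-2-carbaldehyde
Product: 11 2-ethynyl-5,7,8-trimethoxy-4H-chromen-4-one
Conditions: Me3SiCHN2, LiN(iPr)2 (LDA), THF, −78 °C; added to 10 in THF, −78 °C to rt
Reagents that add atoms: trimethylsilyldiazomethane, C[Si](C)(C)C=[N+]=[N-]
Why: In this Colvin rearrangement the lithiated silyldiazomethane adds to the aldehyde, which is far more electrophilic than the vinylogous-ester carbonyl C4, and Peterson loss of Me3SiOLi, loss of N2 and a 1,2-hydrogen shift of the alkylidene carbene give the terminal alkyne without a protic nucleophile that could add to the pyranone.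

**Step 7**
Reactants: 12 tetravinyltin Sn(CH=CH2)4; 13 chromium hexacarbonyl Cr(CO)6
Product: 16 pentacarbonyl[methoxy(vinyl)carbene]chromium, via vinyllithium 14 (not isolated), via lithium acylchromate 15 (not isolated)
Conditions: Sn(CH=CH2)4, MeLi, Et2O, 0 °C; Cr(CO)6, 0 °C to rt; Me3OBF4, H2O/CH2Cl2, 0 °C; kept as a cold dilute solution and used the same day
Reagents that add atoms: trimethyloxonium tetrafluoroborate, C[O+](C)C.F[B-](F)(F)F
Why: In this Fischer carbene synthesis tin–lithium exchange gives vinyllithium, which adds to a CO ligand of Cr(CO)6, and the acylchromate is O-methylated by the Meerwein salt; the complex is prone to polymerise and is therefore not concentrated or stored.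

**Step 8**
Reactants: 11 2-ethynyl-5,7,8-trimethoxy-4H-chromen-4-one; 16 pentacarbonyl[methoxy(vinyl)carbene]chromium
Product: 18 2-(2-hydroxy-5-methoxyphenyl)-5,7,8-trimethoxy-4H-chromen-4-one, via tricarbonylchromium arene complex 17 (not isolated)
Conditions: 16 (2 equiv, two portions), THF (0.1 M), 45–50 °C, Ar; then air, light, Et2O, rt
Reagents that add atoms: none
Why: Thermal loss of a cis CO ligand from 16 lets the alkyne of 11 bind and insert into the Cr=C bond to give a vinylcarbene, CO insertion gives the chromium-bound dienylketene, and 6π electrocyclisation onto the vinyl terminus followed by enolisation gives the η6-phenol complex 17, from which air removes Cr(CO)3. The closest known reaction is the Dötz benzannulation of alkenyl(alkoxy)carbene chromium complexes with terminal alkynes, which gives 4-alkoxyphenols. Ring B is closed by the 6π electrocyclic ring closure that forms C2'–C3', after the two insertions have formed C5'–C6' and C1'–C2'. No stereocentre is formed. The step needs regioselective alkyne insertion and chemoselectivity for the alkyne over C2=C3 of the pyranone: the unsubstituted alkyne carbon bonds to the carbene carbon for steric reasons, so the chromone-bearing carbon becomes C1' between C2'–OH and C6'–H, and coordinatively unsaturated zerovalent chromium binds an alkyne far better than a push–pull alkene at this temperature. The excess of freshly made 16 offsets its polymerisation and the slower insertion expected for an alkyne conjugated to the pyranone.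

**Step 9**
Reactants: 18 2-(2-hydroxy-5-methoxyphenyl)-5,7,8-trimethoxy-4H-chromen-4-one
Product: 19 2-(2,5-dimethoxyphenyl)-5,7,8-trimethoxy-4H-chromen-4-one
Conditions: MeI, K2CO3, acetone, reflux
Reagents that add atoms: iodomethane, CI
Why: Williamson etherification of the only free phenol completes the 2',5'-dimethoxy pattern of ring B.

**Step 10**
Reactants: 19 2-(2,5-dimethoxyphenyl)-5,7,8-trimethoxy-4H-chromen-4-one
Product: 20 5-hydroxy-7,8,2',5'-tetramethoxyflavone
Conditions: BCl3 (1.5 equiv), CH2Cl2, −78 to 0 °C; then H2O/MeOH
Reagents that add atoms: none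
Why: In this chelation-directed Lewis-acid ether cleavage boron bridges the C4 carbonyl and the peri 5-OMe in a six-membered chelate, so chloride removes only that methyl group, while the 7-, 8-, 2'- and 5'-methoxy groups cannot chelate and survive at low temperature.

**Compound list**
1 | 3,4,5-trimethoxyphenol | COc1cc(O)cc(OC)c1OC | starting material
2 | 1,2,3,5-tetramethoxybenzene | COc1cc(OC)c(OC)c(OC)c1 | intermediate
3 | acetyl chloride | CC(=O)Cl | starting material
4 | 2,3,4,6-tetramethoxyacetophenone | CC(=O)c1c(OC)cc(OC)c(OC)c1OC | intermediate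
5 | 2-hydroxy-3,4,6-trimethoxyacetophenone | CC(=O)c1c(OC)cc(OC)c(OC)c1O | intermediate
6 | diethyl oxalate | CCOC(=O)C(=O)OCC | starting material
7 | ethyl 4-(2-hydroxy-3,4,6-trimethoxyphenyl)-2,4-dioxobutanoate | CCOC(=O)C(=O)CC(=O)c1c(OC)cc(OC)c(OC)c1O | intermediate
8 | ethyl 5,7,8-trimethoxy-4-oxo-4H-chromene-2-carboxylate | CCOC(=O)c1cc(=O)c2c(OC)cc(OC)c(OC)c2o1 | intermediate
9 | 2-(hydroxymethyl)-5,7,8-trimethoxy-4H-chromen-4-one | OCc1cc(=O)c2c(OC)cc(OC)c(OC)c2o1 | intermediate
10 | 5,7,8-trimethoxy-4-oxo-4H-chromene-2-carbaldehyde | O=Cc1cc(=O)c2c(OC)cc(OC)c(OC)c2o1 | intermediate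
11 | 2-ethynyl-5,7,8-trimethoxy-4H-chromen-4-one | C#Cc1cc(=O)c2c(OC)cc(OC)c(OC)c2o1 | intermediate
12 | tetravinyltin Sn(CH=CH2)4 | C=C[Sn](C=C)(C=C)C=C | starting material
13 | chromium hexacarbonyl Cr(CO)6 | O=C=[Cr](=C=O)(=C=O)(=C=O)(=C=O)=C=O | starting material
14 | vinyllithium | [Li]C=C | intermediate
15 | lithium pentacarbonyl(1-oxidoprop-2-en-1-ylidene)chromate, Li[(CO)5CrC(O)CH=CH2] | C=CC(O[Li])=[Cr](=C=O)(=C=O)(=C=O)(=C=O)=C=O | intermediate
16 | pentacarbonyl[methoxy(vinyl)carbene]chromium, (CO)5Cr=C(OMe)CH=CH2 | C=CC(OC)=[Cr](=C=O)(=C=O)(=C=O)(=C=O)=C=O | intermediate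
17 | tricarbonyl[η6-2-(2-hydroxy-5-methoxyphenyl)-5,7,8-trimethoxy-4H-chromen-4-one]chromium, Cr(CO)3 on ring B | COc1ccc(O)c(-c2cc(=O)c3c(OC)cc(OC)c(OC)c3o2)c1.O=C=[Cr](=C=O)=C=O | intermediate
18 | 2-(2-hydroxy-5-methoxyphenyl)-5,7,8-trimethoxy-4H-chromen-4-one | COc1ccc(O)c(-c2cc(=O)c3c(OC)cc(OC)c(OC)c3o2)c1 | intermediate
19 | 2-(2,5-dimethoxyphenyl)-5,7,8-trimethoxy-4H-chromen-4-one | COc1ccc(OC)c(-c2cc(=O)c3c(OC)cc(OC)c(OC)c3o2)c1 | intermediate
20 | 5-hydroxy-7,8,2',5'-tetramethoxyflavone | COc1ccc(OC)c(-c2cc(=O)c3c(O)cc(OC)c(OC)c3o2)c1 | target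

**Total step count:** 10

**Longest linear sequence:** 9 steps (steps 1–6, then 8–10, from 3,4,5-trimethoxyphenol); step 7 is a one-step side branch.

**Steps most likely to fail**

Step 8. Alkyne insertion may be slow for the pyranone-conjugated alkyne, so that polymerisation and thermal decay of the vinyl complex, or oligomerisation of the alkyne, take over before the benzannulation is complete. The fallback sets out from acetophenone 5 and comes back at flavone 19. Acetophenone 5 would be condensed with commercial 2,5-dimethoxybenzaldehyde (KOH, EtOH, rt, Claisen–Schmidt condensation) to (E)-1-(2-hydroxy-3,4,6-trimethoxyphenyl)-3-(2,5-dimethoxyphenyl)prop-2-en-1-one F1. F1 would then be cyclised and dehydrogenated with catalytic I2 in DMSO at 130 °C to give 19. Steps 3–9 then fall away and step 10 follows.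

Step 7. The parent vinyl complex may polymerise during O-methylation and handling, leaving too little reagent for step 8. The fallback sets out from Cr(CO)6 13 and comes back at phenol 18.
- Cr(CO)6 13 would be acylated with (E)-2-(trimethylsilyl)vinyllithium, made from commercial (E)-(2-bromovinyl)trimethylsilane and t-BuLi in Et2O at −78 °C.
- O-methylation with Me3OBF4 would give the storable β-silylvinyl surrogate pentacarbonyl[methoxy((E)-2-(trimethylsilyl)vinyl)carbene]chromium F2.
- Benzannulation of F2 with alkyne 11 under the conditions of step 8 should pass through the same vinylketene. The cyclohexadienone should then aromatise by a 1,3-shift of silicon from C3' to oxygen, giving after air decomplexation 2-[5-methoxy-2-(trimethylsilyloxy)phenyl]-5,7,8-trimethoxy-4H-chromen-4-one F3.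
- Dilute HCl in MeOH would cleave F3 to 18.

Step 6. The lithium reagent may attack the pyranone (ring opening at C2) instead of the aldehyde, or the base may degrade the Michael-accepting product. The fallback sets out from aldehyde 10 and comes back at alkyne 11.
- Aldehyde 10 would be converted with CBr4/PPh3 (CH2Cl2, 0 °C, Ramirez olefination) into 2-(2,2-dibromovinyl)-5,7,8-trimethoxy-4H-chromen-4-one F4.
- The bromine trans to the chromone would be removed with Bu3SnH and catalytic Pd(PPh3)4 (zerovalent palladium) to give (Z)-2-(2-bromovinyl)-5,7,8-trimethoxy-4H-chromen-4-one F5.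
- Anti elimination of HBr from F5 with DBU in THF would give 11 without any organolithium.

**Further compounds**
F1 | step 8 | (E)-1-(2-hydroxy-3,4,6-trimethoxyphenyl)-3-(2,5-dimethoxyphenyl)prop-2-en-1-one | COc1ccc(OC)c(/C=C/C(=O)c2c(OC)cc(OC)c(OC)c2O)c1
F2 | step 7 | pentacarbonyl[methoxy((E)-2-(trimethylsilyl)vinyl)carbene]chromium | C[Si](C)(C)/C=C/C(OC)=[Cr](=C=O)(=C=O)(=C=O)(=C=O)=C=O
F3 | step 7 | 2-[5-methoxy-2-(trimethylsilyloxy)phenyl]-5,7,8-trimethoxy-4H-chromen-4-one | COc1ccc(O[Si](C)(C)C)c(-c2cc(=O)c3c(OC)cc(OC)c(OC)c3o2)c1
F4 | step 6 | 2-(2,2-dibromovinyl)-5,7,8-trimethoxy-4H-chromen-4-one | BrC(Br)=Cc1cc(=O)c2c(OC)cc(OC)c(OC)c2o1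
F5 | step 6 | (Z)-2-(2-bromovinyl)-5,7,8-trimethoxy-4H-chromen-4-one | Br/C=C\c1cc(=O)c2c(OC)cc(OC)c(OC)c2o1
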